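**Strategy.** The dihydrofuran ring is opened at the C2–C3 bond. C2 is a benzylic ether carbon (bonded to O1 and the guaiacyl ring) and the acyloxymethyl arm on C3 is a reduced ester, so C3 becomes the carbene carbon of an aryldiazoacetate placed ortho to an ArCH2O ether on ring A (the benzo ring). A chiral dirhodium carboxylate inserts this carbene into one enantiotopic OCH2Ar hydrogen, closing the five-membered ring and setting C2 and C3 in one operation; base epimerisation at C3 then gives the trans series. The precursor is built from 5-iodovanillin, whose aldehyde is carried as a cinnamate and revealed as the enal by reduction and allylic oxidation.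

Key step: step 6

Assumption: Rh2(S-PTTL)4 (dirhodium tetrakis[N-phthaloyl-(S)-tert-leucinate], divalent rhodium) is taken to induce the 2R configuration on this substrate. If the opposite sense is found, the mirror-image catalyst from (R)-tert-leucine is used with no other change. Ethyl esters are used throughout so that commercial ethyl diazoacetate serves directly.

**Step 1**
Reactants: 1 vanillin; 2 triisopropylsilyl chloride
Product: 3 3-methoxy-4-(triisopropylsilyloxy)benzaldehyde
Conditions: TIPSCl, imidazole, DMF, rt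
Reagents that add atoms: 2 triisopropylsilyl chloride, CC(C)[Si](Cl)(C(C)C)C(C)C
Why: Imidazole-promoted O-silylation of the phenol should give a hindered aryl silyl ether able to survive the basic, reductive and oxidative steps that follow.

**Step 2**
Reactants: 3 3-methoxy-4-(triisopropylsilyloxy)benzaldehyde
Product: 4 [3-methoxy-4-(triisopropylsilyloxy)phenyl]methanol
Conditions: NaBH4, MeOH–THF, 0 °C
Reagents that add atoms: none
Why: Borohydride reduction of an aryl aldehyde should give the benzylic alcohol without touching the silyl ether.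

**Step 3**
Reactants: 5 5-iodovanillin (4-hydroxy-3-iodo-5-methoxybenzaldehyde); 4 [3-methoxy-4-(triisopropylsilyloxy)phenyl]methanol
Product: 6 3-iodo-5-methoxy-4-{[3-methoxy-4-(triisopropylsilyloxy)benzyl]oxy}benzaldehyde
Conditions: PPh3, DIAD, THF, 0 °C to rt
Reagents that add atoms: none
Why: Mitsunobu etherification should work well because the phenol of 5 is acidic (ortho iodine, para formyl) and 4 is an unhindered primary benzylic alcohol, so no benzylic halide is needed.

**Step 4**
Reactants: 6 3-iodo-5-methoxy-4-{[3-methoxy-4-(triisopropylsilyloxy)benzyl]oxy}benzaldehyde; 7 ethyl (triphenylphosphoranylidene)acetate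
Product: 8 ethyl (E)-3-(3-iodo-5-methoxy-4-{[3-methoxy-4-(triisopropylsilyloxy)benzyl]oxy}phenyl)acrylate
Conditions: Ph3P=CHCO2Et, toluene, 80 °C
Reagents that add atoms: 7 ethyl (triphenylphosphoranylidene)acetate, CCOC(=O)C=P(c1ccccc1)(c1ccccc1)c1ccccc1
Why: Wittig olefination with a stabilised ylide should give the E-cinnamate, which stores the three-carbon side chain at the ester oxidation level.

**Step 5**
Reactants: 8 ethyl (E)-3-(3-iodo-5-methoxy-4-{[3-methoxy-4-(triisopropylsilyloxy)benzyl]oxy}phenyl)acrylate; 9 ethyl diazoacetate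
Product: 10 ethyl (E)-3-(3-(1-diazo-2-ethoxy-2-oxoethyl)-5-methoxy-4-{[3-methoxy-4-(triisopropylsilyloxy)benzyl]oxy}phenyl)acrylate
Conditions: N2CHCO2Et, Pd(PPh3)4 (cat.), Ag2CO3, Et3N, toluene, rt
Reagents that add atoms: 9 ethyl diazoacetate, CCOC(=O)C=[N+]=[N-]
Why: Palladium-catalysed cross-coupling of an aryl iodide with the C–H bond of an acceptor diazo compound (oxidative addition at zerovalent palladium, silver-assisted iodide abstraction, deprotonative palladation of the diazoacetate, reductive elimination) should install the intact diazoacetate at the iodine-bearing carbon at room temperature.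

**Step 6**
Reactants: 10 ethyl (E)-3-(3-(1-diazo-2-ethoxy-2-oxoethyl)-5-methoxy-4-{[3-methoxy-4-(triisopropylsilyloxy)benzyl]oxy}phenyl)acrylate
Product: 11 ethyl (2R,3S)-5-[(E)-3-ethoxy-3-oxoprop-1-en-1-yl]-7-methoxy-2-[3-methoxy-4-(triisopropylsilyloxy)phenyl]-2,3-dihydrobenzofuran-3-carboxylate (cis)
Conditions: Rh2(S-PTTL)4 (cat.), toluene, −60 °C, slow addition of 10
Reagents that add atoms: none
Why: The dirhodium carboxylate should expel N2 from 10 to give a transient catalyst-bound donor/acceptor carbene at the future C3, which inserts into one of the two enantiotopic C–H bonds of the OCH2Ar group through a concerted, asynchronous three-centre transition state with hydride-transfer character. The closest known reaction type is the enantioselective intramolecular carbenoid C–H insertion of 2-(benzyloxy)aryl diazoacetates, which gives cis-2-aryl-2,3-dihydrobenzofuran-3-carboxylates. The dihydrofuran ring closes by 1,5-insertion through a five-membered cyclic transition state (C3, C3a, C7a, O1, C2), forming the C2–C3 bond. C2 is set by the chiral carboxylate pocket of the catalyst, which selects one enantiotopic hydrogen, and C3 is set relative to C2 by the kinetic preference of this catalyst family for the cis transition state, so (2R,3S) is expected. Site selectivity is secured because this is the only C–H bond in a 1,5 relationship to the carbene, and it is doubly activated by O1 and by the electron-rich silyloxy/methoxy arene. The C7 methoxy group cannot reach the carbene, the trans-disubstituted electron-poor cinnamate is a poor cyclopropanation partner, and low temperature with slow addition should suppress carbene dimerisation.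

**Step 7**
Reactants: 11 ethyl (2R,3S)-5-[(E)-3-ethoxy-3-oxoprop-1-en-1-yl]-7-methoxy-2-[3-methoxy-4-(triisopropylsilyloxy)phenyl]-2,3-dihydrobenzofuran-3-carboxylate (cis)
Product: 12 ethyl (2R,3R)-5-[(E)-3-ethoxy-3-oxoprop-1-en-1-yl]-7-methoxy-2-[3-methoxy-4-(triisopropylsilyloxy)phenyl]-2,3-dihydrobenzofuran-3-carboxylate (trans)
Conditions: NaOEt (cat.), EtOH–THF, 0 °C to rt
Reagents that add atoms: none
Why: Base-mediated enolisation and reprotonation at C3 should move the ester to the less hindered face (thermodynamic trans) while C2 stays untouched; ring-opening by beta-elimination of O1 is disfavoured because the ring C2–O1 bond lies orthogonal to the enolate pi system, and matching ethoxide to the ethyl esters avoids transesterification.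

**Step 8**
Reactants: 12 ethyl (2R,3R)-5-[(E)-3-ethoxy-3-oxoprop-1-en-1-yl]-7-methoxy-2-[3-methoxy-4-(triisopropylsilyloxy)phenyl]-2,3-dihydrobenzofuran-3-carboxylate (trans)
Product: 13 (E)-3-{(2R,3S)-3-(hydroxymethyl)-7-methoxy-2-[3-methoxy-4-(triisopropylsilyloxy)phenyl]-2,3-dihydrobenzofuran-5-yl}prop-2-en-1-ol
Conditions: i-Bu2AlH (excess), CH2Cl2, −78 to 0 °C; aq. potassium sodium tartrate
Reagents that add atoms: none
Why: Exhaustive hydride reduction with i-Bu2AlH should convert the C3 ester into the hydroxymethyl group and the cinnamate into the cinnamyl alcohol by clean 1,2-reduction; the C3 descriptor changes from R to S only through the priority change, not through inversion.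

**Step 9**
Reactants: 13 (E)-3-{(2R,3S)-3-(hydroxymethyl)-7-methoxy-2-[3-methoxy-4-(triisopropylsilyloxy)phenyl]-2,3-dihydrobenzofuran-5-yl}prop-2-en-1-ol
Product: 14 (E)-3-{(2R,3S)-3-(hydroxymethyl)-7-methoxy-2-[3-methoxy-4-(triisopropylsilyloxy)phenyl]-2,3-dihydrobenzofuran-5-yl}acrylaldehyde
Conditions: MnO2 (activated, excess), CH2Cl2, rt
Reagents that add atoms: none
Why: Activated MnO2 oxidises allylic (cinnamyl) alcohols far faster than saturated primary alcohols, so the enal should form chemoselectively with retention of the E geometry and the C3 hydroxymethyl group is left free for acylation.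

**Step 10**
Reactants: 14 (E)-3-{(2R,3S)-3-(hydroxymethyl)-7-methoxy-2-[3-methoxy-4-(triisopropylsilyloxy)phenyl]-2,3-dihydrobenzofuran-5-yl}acrylaldehyde; 15 3-methylbutanoyl chloride (isovaleryl chloride)
Product: 16 {(2R,3S)-7-methoxy-2-[3-methoxy-4-(triisopropylsilyloxy)phenyl]-5-[(E)-3-oxoprop-1-en-1-yl]-2,3-dihydrobenzofuran-3-yl}methyl 3-methylbutanoate
Conditions: i-PrCH2COCl, pyridine, DMAP (cat.), CH2Cl2, 0 °C
Reagents that add atoms: 15 3-methylbutanoyl chloride, CC(C)CC(Cl)=O
Why: Nucleophilic-catalysed acylation of the only free hydroxyl group should give the isovalerate; the enal and the silyl-protected phenol are inert to these conditions.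

**Step 11**
Reactants: 16 {(2R,3S)-7-methoxy-2-[3-methoxy-4-(triisopropylsilyloxy)phenyl]-5-[(E)-3-oxoprop-1-en-1-yl]-2,3-dihydrobenzofuran-3-yl}methyl 3-methylbutanoate
Product: 17 [(2R,3S)-2-(4-hydroxy-3-methoxyphenyl)-7-methoxy-5-[(E)-3-oxoprop-1-en-1-yl]-2,3-dihydrobenzofuran-3-yl]methyl 3-methylbutanoate (target)
Conditions: Bu4NF, AcOH, THF, 0 °C
Reagents that add atoms: none
Why: Fluoride-induced cleavage of the aryl silyl ether, buffered with acetic acid so that no free phenoxide can open the ring through a quinone methide or attack the ester, should release the phenol and leave the enal, the isovalerate and both stereocentres intact.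

**Compound list**

1 | vanillin | COc1cc(C=O)ccc1O | starting material
2 | triisopropylsilyl chloride | CC(C)[Si](Cl)(C(C)C)C(C)C | starting material
3 | 3-methoxy-4-(triisopropylsilyloxy)benzaldehyde | COc1cc(C=O)ccc1O[Si](C(C)C)(C(C)C)C(C)C | intermediate
4 | [3-methoxy-4-(triisopropylsilyloxy)phenyl]methanol | COc1cc(CO)ccc1O[Si](C(C)C)(C(C)C)C(C)C | intermediate
5 | 5-iodovanillin (4-hydroxy-3-iodo-5-methoxybenzaldehyde) | COc1cc(C=O)cc(I)c1O | starting material
6 | 3-iodo-5-methoxy-4-{[3-methoxy-4-(triisopropylsilyloxy)benzyl]oxy}benzaldehyde | COc1cc(C=O)cc(I)c1OCc1ccc(O[Si](C(C)C)(C(C)C)C(C)C)c(OC)c1 | intermediate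
7 | ethyl (triphenylphosphoranylidene)acetate | CCOC(=O)C=P(c1ccccc1)(c1ccccc1)c1ccccc1 | starting material
8 | ethyl (E)-3-(3-iodo-5-methoxy-4-{[3-methoxy-4-(triisopropylsilyloxy)benzyl]oxy}phenyl)acrylate | CCOC(=O)/C=C/c1cc(I)c(OCc2ccc(O[Si](C(C)C)(C(C)C)C(C)C)c(OC)c2)c(OC)c1 | intermediate
9 | ethyl diazoacetate | CCOC(=O)C=[N+]=[N-] | starting material
10 | ethyl (E)-3-(3-(1-diazo-2-ethoxy-2-oxoethyl)-5-methoxy-4-{[3-methoxy-4-(triisopropylsilyloxy)benzyl]oxy}phenyl)acrylate | CCOC(=O)/C=C/c1cc(OC)c(OCc2ccc(O[Si](C(C)C)(C(C)C)C(C)C)c(OC)c2)c(c1)C(=[N+]=[N-])C(=O)OCC | intermediate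
11 | ethyl (2R,3S)-5-[(E)-3-ethoxy-3-oxoprop-1-en-1-yl]-7-methoxy-2-[3-methoxy-4-(triisopropylsilyloxy)phenyl]-2,3-dihydrobenzofuran-3-carboxylate (cis) | COc1cc([C@@H]2Oc3c(OC)cc(/C=C/C(=O)OCC)cc3[C@@H]2C(=O)OCC)ccc1O[Si](C(C)C)(C(C)C)C(C)C | intermediate
12 | ethyl (2R,3R)-5-[(E)-3-ethoxy-3-oxoprop-1-en-1-yl]-7-methoxy-2-[3-methoxy-4-(triisopropylsilyloxy)phenyl]-2,3-dihydrobenzofuran-3-carboxylate (trans) | COc1cc([C@@H]2Oc3c(OC)cc(/C=C/C(=O)OCC)cc3[C@H]2C(=O)OCC)ccc1O[Si](C(C)C)(C(C)C)C(C)C | intermediate
13 | (E)-3-{(2R,3S)-3-(hydroxymethyl)-7-methoxy-2-[3-methoxy-4-(triisopropylsilyloxy)phenyl]-2,3-dihydrobenzofuran-5-yl}prop-2-en-1-ol | COc1cc([C@@H]2Oc3c(OC)cc(/C=C/CO)cc3[C@H]2CO)ccc1O[Si](C(C)C)(C(C)C)C(C)C | intermediate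
14 | (E)-3-{(2R,3S)-3-(hydroxymethyl)-7-methoxy-2-[3-methoxy-4-(triisopropylsilyloxy)phenyl]-2,3-dihydrobenzofuran-5-yl}acrylaldehyde | COc1cc([C@@H]2Oc3c(OC)cc(/C=C/C=O)cc3[C@H]2CO)ccc1O[Si](C(C)C)(C(C)C)C(C)C | intermediate
15 | 3-methylbutanoyl chloride (isovaleryl chloride) | CC(C)CC(Cl)=O | starting material
16 | {(2R,3S)-7-methoxy-2-[3-methoxy-4-(triisopropylsilyloxy)phenyl]-5-[(E)-3-oxoprop-1-en-1-yl]-2,3-dihydrobenzofuran-3-yl}methyl 3-methylbutanoate | COc1cc([C@@H]2Oc3c(OC)cc(/C=C/C=O)cc3[C@H]2COC(=O)CC(C)C)ccc1O[Si](C(C)C)(C(C)C)C(C)C | intermediate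
17 | [(2R,3S)-2-(4-hydroxy-3-methoxyphenyl)-7-methoxy-5-[(E)-3-oxoprop-1-en-1-yl]-2,3-dihydrobenzofuran-3-yl]methyl 3-methylbutanoate | COc1cc([C@@H]2Oc3c(OC)cc(/C=C/C=O)cc3[C@H]2COC(=O)CC(C)C)ccc1O | target

**Step count.** Total: 11 steps. Longest linear sequence: 11 steps (vanillin 1 to target 17; 9 steps from 5-iodovanillin 5).

**Steps most likely to fail**

Step 6. The catalyst may discriminate poorly between the two enantiotopic benzylic hydrogens on this trisubstituted ring A, may favour the wrong one, or the carbene may dimerise before it inserts. The fallback replaces catalyst control by a covalent auxiliary that turns the stereoisomers into separable diastereomers. It sets out from iodide 8. Methyl (S)-lactate is acylated with glyoxylic acid chloride p-toluenesulfonylhydrazone (PhNMe2, then Et3N, CH2Cl2, 0 °C) to give methyl (S)-2-(2-diazoacetoxy)propanoate F1. F1 is coupled with 8 under the Pd(PPh3)4/Ag2CO3/Et3N conditions of step 5 to give the lactate-bearing aryldiazoacetate F2. Decomposition of F2 with Rh2(S-DOSP)4 (dirhodium tetrakis[(S)-N-(4-dodecylphenylsulfonyl)prolinate]) or achiral Rh2(OAc)4, then equilibration of C3 with DBU and chromatographic separation of the diastereomers, should give the (2R,3R)-trans lactate ester F3. Reduction of F3 with excess i-Bu2AlH cleaves the auxiliary and reduces the cinnamate, and the route is rejoined at diol 13.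

Step 5. Oxidative addition and diazo transfer at the iodide flanked by the bulky benzyloxy group may be slow, so the diazoacetate may be consumed by palladium-carbene pathways or by slow dipolar cycloaddition to the cinnamate. The fallback builds the arylacetate first and introduces the diazo group afterwards. It sets out from iodide 8. Negishi-type coupling with the Reformatsky reagent ethyl (bromozincio)acetate F4 (BrZnCH2CO2Et, from ethyl bromoacetate and zinc dust; Pd(dba)2/Q-Phos, THF, rt) gives the ethyl arylacetate F5. Regitz diazo transfer to F5 (4-acetamidobenzenesulfonyl azide, DBU, MeCN, 0 °C to rt) takes place only at the doubly activated ArCH2CO2Et position and returns to the route at diazoacetate 10.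

Step 7. Epimerisation at C3 may stall short of completion, or ethoxide may remove the aryl silyl ether or trigger ring-opening. The fallback inverts C2 under acid instead of C3 under base. It sets out from diazoacetate 10. Insertion with the mirror-image catalyst Rh2(R-PTTL)4 gives the enantiomeric cis ester, ethyl (2S,3R)-5-[(E)-3-ethoxy-3-oxoprop-1-en-1-yl]-7-methoxy-2-[3-methoxy-4-(triisopropylsilyloxy)phenyl]-2,3-dihydrobenzofuran-3-carboxylate F6, which already has the C3 configuration of 12. Treatment with CF3CO2H or BF3·OEt2 in CH2Cl2 at 0 °C reversibly ionises the C2–O1 bond, assisted by the para-silyloxy arene, and re-closure under thermodynamic control should place the aryl group trans to the ester. The route is rejoined at trans ester 12.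

**Further compounds**

F1 | step 6 | methyl (S)-2-(2-diazoacetoxy)propanoate | C[C@H](OC(=O)C=[N+]=[N-])C(=O)OC
F2 | step 6 | (S)-1-methoxy-1-oxopropan-2-yl 2-diazo-2-(5-[(E)-3-ethoxy-3-oxoprop-1-en-1-yl]-3-methoxy-2-{[3-methoxy-4-(triisopropylsilyloxy)benzyl]oxy}phenyl)acetate | CCOC(=O)/C=C/c1cc(OC)c(OCc2ccc(O[Si](C(C)C)(C(C)C)C(C)C)c(OC)c2)c(c1)C(=[N+]=[N-])C(=O)O[C@@H](C)C(=O)OC
F3 | step 6 | (S)-1-methoxy-1-oxopropan-2-yl (2R,3R)-5-[(E)-3-ethoxy-3-oxoprop-1-en-1-yl]-7-methoxy-2-[3-methoxy-4-(triisopropylsilyloxy)phenyl]-2,3-dihydrobenzofuran-3-carboxylate | COc1cc([C@@H]2Oc3c(OC)cc(/C=C/C(=O)OCC)cc3[C@H]2C(=O)O[C@@H](C)C(=O)OC)ccc1O[Si](C(C)C)(C(C)C)C(C)C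
F4 | step 5 | ethyl (bromozincio)acetate | CCOC(=O)C[Zn]Br
F5 | step 5 | ethyl (E)-3-(3-(2-ethoxy-2-oxoethyl)-5-methoxy-4-{[3-methoxy-4-(triisopropylsilyloxy)benzyl]oxy}phenyl)acrylate | CCOC(=O)/C=C/c1cc(OC)c(OCc2ccc(O[Si](C(C)C)(C(C)C)C(C)C)c(OC)c2)c(c1)CC(=O)OCC
F6 | step 7 | ethyl (2S,3R)-5-[(E)-3-ethoxy-3-oxoprop-1-en-1-yl]-7-methoxy-2-[3-methoxy-4-(triisopropylsilyloxy)phenyl]-2,3-dihydrobenzofuran-3-carboxylate (cis) | COc1cc([C@H]2Oc3c(OC)cc(/C=C/C(=O)OCC)cc3[C@H]2C(=O)OCC)ccc1O[Si](C(C)C)(C(C)C)C(C)C
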